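## Retrosynthetic overview (labdane numbering C1–C16 is used for positions)

1. Target ⇒ acetylation of the 3β‑OH; butenolide ⇒ 3‑alkylfuran (singlet oxygen, then NaBH4; last ring made).
2. C9 carbinol and C11–C12 bond ⇒ 9α,11‑spiro‑epoxide + (furan‑3‑yl)methyl Grignard; epoxide ⇒ exocyclic alkene ⇒ C9 ketone.
3. trans‑Decalin hydroxy ketone ⇒ hydrogenation/reduction of a bicyclic trienedione whose only stereocentre, C10, relays C5, C8, C3 and later C9.
4. Trienedione ⇒ catalytic enantioselective 6‑endo‑dig addition of a phenol ortho carbon to a tethered ynone: ring B is the benzene ring present from the start, ring A closes on it (C10–C1) as aromaticity is lost.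
5. Phenol–ynone ⇒ 3‑bromo‑2,6‑dimethylphenol (from 2,6‑dimethylaniline) + methyl isobutyrate (C4–C5, enolate arylation) + ethynyltrimethylsilane (C1–C2).

The cinchona-ammonium catalyst of the key step is defined as the pseudoenantiomer that gives the (S)-configured quaternary centre.

## Route

Step 1
Reactants: 1 2,6-dimethylaniline
Product: 2 3-bromo-2,6-dimethylaniline
Conditions: NBS (1.05 equiv), conc. H2SO4, 0 °C to rt
Reagents that add atoms: N-bromosuccinimide, O=C1CCC(=O)N1Br
Why: In concentrated sulfuric acid the amine is fully protonated, so the meta-directing anilinium group and both ortho/para-directing methyl groups steer the electrophilic aromatic bromination to C3.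

Step 2
Reactants: 2 3-bromo-2,6-dimethylaniline
Product: 4 3-bromo-2,6-dimethylphenol, via diazonium salt 3 (not isolated)
Conditions: NaNO2, aq H2SO4, 0 °C; then boiling aq H2SO4
Reagents that add atoms: water, O
Why: Diazotisation followed by thermal hydrolysis of the arenediazonium ion (hydroxydediazoniation) replaces NH2 by OH and leaves the aryl bromide untouched.

Step 3
Reactants: 4 3-bromo-2,6-dimethylphenol
Product: 5 tert-butyl(3-bromo-2,6-dimethylphenoxy)dimethylsilane
Conditions: TBSCl, imidazole, DMF, 40 °C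
Reagents that add atoms: tert-butyldimethylsilyl chloride, CC(C)(C)[Si](C)(C)Cl
Why: Imidazole-mediated O-silylation masks the acidic phenol for the strongly basic enolate coupling and gives a fluoride-labile group.

Step 4
Reactants: 5 tert-butyl(3-bromo-2,6-dimethylphenoxy)dimethylsilane; 6 methyl 2-methylpropanoate (methyl isobutyrate)
Product: 8 methyl 2-[3-(tert-butyldimethylsilyloxy)-2,4-dimethylphenyl]-2-methylpropanoate, via lithium ester enolate 7 (not isolated)
Conditions: LiNCy2, Pd(dba)2 (2 mol%), P(t-Bu)3 (2 mol%), toluene, rt to 50 °C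
Reagents that add atoms: none
Why: Palladium-catalysed α-arylation of an ester enolate forges the benzylic quaternary carbon C4, the ester having only one enolisable position and the bulky electron-rich phosphine promoting reductive elimination at the hindered carbon.

Step 5
Reactants: 8 methyl 2-[3-(tert-butyldimethylsilyloxy)-2,4-dimethylphenyl]-2-methylpropanoate; 9 ethynyltrimethylsilane
Product: 12 4-(3-hydroxy-2,4-dimethylphenyl)-4-methylpent-1-yn-3-one, via lithium silylacetylide 10 (not isolated), via bis-silyl ynone 11 (not isolated)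
Conditions: 9, n-BuLi, THF, −78 °C; BF3·OEt2, then 8, −78 to −40 °C; aq NH4Cl; crude + TBAF, AcOH, THF, 0 °C to rt
Reagents that add atoms: none
Why: BF3-mediated acylation of the lithium acetylide by the ester stops at the ynone because the boron-bound tetrahedral adduct survives until work-up, and acetic-acid-buffered fluoride then removes both silyl groups while keeping the phenol protonated so that no uncatalysed cyclisation occurs.

Step 6 (key step)
Reactants: 12 4-(3-hydroxy-2,4-dimethylphenyl)-4-methylpent-1-yn-3-one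
Product: 13 (8aS)-2,5,5,8a-tetramethylnaphthalene-1,6(5H,8aH)-dione
Conditions: N-(9-anthracenylmethyl)-O-allylcinchoninium or -cinchonidinium bromide (10 mol%, the pseudoenantiomer that delivers 8aS), powdered Cs2CO3 (20 mol%), toluene (0.02 M), −40 to −20 °C
Reagents that add atoms: none
Why: Proposed new method: catalytic base gives the phenoxide, whose methyl-bearing ortho carbon (the α-carbon of an aromatic enolate) adds 6-endo-dig to the ynone β-carbon that the three-atom tether holds directly above it (O-attack would need an eight-membered ring and the ketone has no enolisable hydrogen), the allenolate is protonated by the next phenol so base and chiral cation turn over, the extra driving force of C≡C to C=C (roughly 10–15 kcal/mol more than an enone Michael addition) outweighs the loss of aromaticity and makes the C–C bond irreversible, and the chiral ammonium cation ion-paired at the oxygen next to the reacting carbon shields one π-face and so sets the quaternary C10, the only stereocentre; the closest known reaction types are cinchona-ammonium phase-transfer alkylation of enolates and alkylative dearomatisation of acylphloroglucinols, base-mediated 6-endo-dig cyclisation of o-hydroxyaryl ynones to chromones, and catalytic asymmetric dearomative Michael additions of 2-naphthols.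

Step 7
Reactants: 13 (8aS)-2,5,5,8a-tetramethylnaphthalene-1,6(5H,8aH)-dione
Product: 15 (2R,4aS,6S,8aS)-6-hydroxy-2,5,5,8a-tetramethyloctahydronaphthalen-1(2H)-one, via saturated dione 14 (not isolated)
Conditions: H2 (4 atm), Pd/C, EtOAc, rt; filter; NaOMe (0.2 equiv), MeOH, rt; then NaBH4 (0.5 equiv), −40 °C
Reagents that add atoms: none
Why: Catalytic hydrogenation delivers hydrogen to the 5,6-alkene from the α-face opposite the angular and 4β methyl groups (as with 4,4-dimethyl-Δ5-3-ketosteroids) to give the trans-decalin, methoxide epimerisation puts the C8 methyl equatorial (8α) because the axial epimer has a syn-diaxial clash with the C10 methyl, and borohydride reduction attacks the less hindered C3 ketone axially from the α-face to give the equatorial 3β-alcohol while the C9 ketone, flanked by C10 and C8, is left.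

Step 8
Reactants: 15 (2R,4aS,6S,8aS)-6-hydroxy-2,5,5,8a-tetramethyloctahydronaphthalen-1(2H)-one
Product: 16 (2S,4aS,6R,8aR)-1,1,4a,6-tetramethyl-5-methylidenedecahydronaphthalen-2-ol
Conditions: Ph3PCH3Br, KOtBu (5 equiv each), toluene, 100 °C
Reagents that add atoms: methyltriphenylphosphonium bromide, C[P+](c1ccccc1)(c1ccccc1)c1ccccc1.[Br-]
Why: Wittig methylenation with excess ylide at high temperature is the standard olefination of hindered 2,2,6-trisubstituted cyclohexanones, creates no stereocentre, and leaves C8 at its thermodynamic configuration (the change of one CIP descriptor is formal only).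

Step 9
Reactants: 16 (2S,4aS,6R,8aR)-1,1,4a,6-tetramethyl-5-methylidenedecahydronaphthalen-2-ol
Product: 17 (1R,2R,4aS,6S,8aS)-2,5,5,8a-tetramethyloctahydro-2H-spiro[naphthalene-1,2'-oxiran]-6-ol
Conditions: mCPBA, NaHCO3, CH2Cl2, 0 °C
Reagents that add atoms: 3-chloroperoxybenzoic acid, OOC(=O)c1cccc(Cl)c1
Why: Prilezhaev epoxidation takes place on the α-face because the axial C10 methyl on the neighbouring carbon lies directly over the β-face of the exocyclic alkene, which puts the C9 oxygen α (axial) and C11 β (equatorial).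

Step 10
Reactants: 18 furan-3-ylmethanol
Product: 19 3-(chloromethyl)furan
Conditions: SOCl2, pyridine, Et2O, 0 °C
Reagents that add atoms: thionyl chloride, O=S(Cl)Cl
Why: Chlorodehydroxylation of the primary alcohol via its chlorosulfite gives the halide needed for the Grignard reagent.

Step 11
Reactants: 17 (1R,2R,4aS,6S,8aS)-2,5,5,8a-tetramethyloctahydro-2H-spiro[naphthalene-1,2'-oxiran]-6-ol; 19 3-(chloromethyl)furan
Product: 21 (1R,2R,4aS,6S,8aS)-1-[2-(furan-3-yl)ethyl]-2,5,5,8a-tetramethyldecahydronaphthalene-1,6-diol, via furylmethyl Grignard 20 (not isolated)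
Conditions: 19, Mg, THF, 0 °C; then 17, CuI (10 mol%), −30 to 0 °C (3 equiv Grignard); aq NH4Cl
Reagents that add atoms: none
Why: Copper-catalysed SN2 opening of the epoxide at its CH2 terminus forms C11–C12 without touching the C9–O bond, so the 9α-hydroxyl set in step 9 is kept, and copper suppresses the ring-carbon reactivity of the furfuryl-type Grignard.

Step 12
Reactants: 21 (1R,2R,4aS,6S,8aS)-1-[2-(furan-3-yl)ethyl]-2,5,5,8a-tetramethyldecahydronaphthalene-1,6-diol
Product: 24 4-{2-[(1R,2R,4aS,6S,8aS)-1,6-dihydroxy-2,5,5,8a-tetramethyldecahydronaphthalen-1-yl]ethyl}furan-2(5H)-one, via furan endoperoxide 22 (not isolated), via hydroxybutenolide 23 (not isolated)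
Conditions: O2, hν, TPP (cat.), i-Pr2NEt, CH2Cl2, −78 °C; then MeOH, NaBH4, 0 °C; 1 M HCl
Reagents that add atoms: dioxygen, O=O
Why: Singlet-oxygen [4+2] cycloaddition to the furan, Kornblum–DeLaMare-type collapse of the endoperoxide by removal of the less hindered bridgehead hydrogen (giving the β-alkyl γ-hydroxybutenolide), then borohydride reduction of its ring-opened aldehyde and acid lactonisation give the β-substituted butenolide.

Step 13
Reactants: 24 4-{2-[(1R,2R,4aS,6S,8aS)-1,6-dihydroxy-2,5,5,8a-tetramethyldecahydronaphthalen-1-yl]ethyl}furan-2(5H)-one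
Product: 25 (2S,4aS,5R,6R,8aS)-5-hydroxy-1,1,4a,6-tetramethyl-5-[2-(5-oxo-2,5-dihydrofuran-3-yl)ethyl]decahydronaphthalen-2-yl acetate (CNP0578261.2)
Conditions: Ac2O, pyridine, DMAP (cat.), CH2Cl2, 0 °C to rt
Reagents that add atoms: acetic anhydride, CC(=O)OC(C)=O
Why: DMAP-catalysed acetylation esterifies only the secondary equatorial 3β-hydroxyl, the tertiary axial C9 hydroxyl being too hindered to react.

## Compound list

1 | 2,6-dimethylaniline | Cc1cccc(C)c1N | starting material
2 | 3-bromo-2,6-dimethylaniline | Cc1ccc(Br)c(C)c1N | intermediate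
3 | 3-bromo-2,6-dimethylbenzenediazonium hydrogen sulfate | Cc1ccc(Br)c(C)c1[N+]#N.OS(=O)(=O)[O-] | intermediate
4 | 3-bromo-2,6-dimethylphenol | Cc1ccc(Br)c(C)c1O | intermediate
5 | tert-butyl(3-bromo-2,6-dimethylphenoxy)dimethylsilane | Cc1ccc(Br)c(C)c1O[Si](C)(C)C(C)(C)C | intermediate
6 | methyl 2-methylpropanoate | CC(C)C(=O)OC | starting material
7 | lithium 1-methoxy-2-methylprop-1-en-1-olate | COC(O[Li])=C(C)C | intermediate
8 | methyl 2-[3-(tert-butyldimethylsilyloxy)-2,4-dimethylphenyl]-2-methylpropanoate | COC(=O)C(C)(C)c1ccc(C)c(O[Si](C)(C)C(C)(C)C)c1C | intermediate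
9 | ethynyltrimethylsilane | C#C[Si](C)(C)C | starting material
10 | lithium (trimethylsilyl)acetylide | [Li]C#C[Si](C)(C)C | intermediate
11 | 4-[3-(tert-butyldimethylsilyloxy)-2,4-dimethylphenyl]-4-methyl-1-(trimethylsilyl)pent-1-yn-3-one | C[Si](C)(C)C#CC(=O)C(C)(C)c1ccc(C)c(O[Si](C)(C)C(C)(C)C)c1C | intermediate
12 | 4-(3-hydroxy-2,4-dimethylphenyl)-4-methylpent-1-yn-3-one | C#CC(=O)C(C)(C)c1ccc(C)c(O)c1C | intermediate
13 | (8aS)-2,5,5,8a-tetramethylnaphthalene-1,6(5H,8aH)-dione | CC1=CC=C2C(C)(C)C(=O)C=C[C@]2(C)C1=O | intermediate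
14 | (2R,4aS,8aS)-2,5,5,8a-tetramethylhexahydronaphthalene-1,6(2H,5H)-dione | O=C1CC[C@@]2(C)[C@@H](CC[C@@H](C)C2=O)C1(C)C | intermediate
15 | (2R,4aS,6S,8aS)-6-hydroxy-2,5,5,8a-tetramethyloctahydronaphthalen-1(2H)-one | O[C@H]1CC[C@@]2(C)[C@@H](CC[C@@H](C)C2=O)C1(C)C | intermediate
16 | (2S,4aS,6R,8aR)-1,1,4a,6-tetramethyl-5-methylidenedecahydronaphthalen-2-ol | O[C@H]1CC[C@@]2(C)[C@@H](CC[C@@H](C)C2=C)C1(C)C | intermediate
17 | (1R,2R,4aS,6S,8aS)-2,5,5,8a-tetramethyloctahydro-2H-spiro[naphthalene-1,2'-oxiran]-6-ol | O[C@H]1CC[C@@]2(C)[C@@H](CC[C@@H](C)[C@]2(O3)C3)C1(C)C | intermediate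
18 | furan-3-ylmethanol | OCc1ccoc1 | starting material
19 | 3-(chloromethyl)furan | ClCc1ccoc1 | intermediate
20 | (furan-3-ylmethyl)magnesium chloride | Cl[Mg]Cc1ccoc1 | intermediate
21 | (1R,2R,4aS,6S,8aS)-1-[2-(furan-3-yl)ethyl]-2,5,5,8a-tetramethyldecahydronaphthalene-1,6-diol | O[C@H]1CC[C@@]2(C)[C@@H](CC[C@@H](C)[C@]2(O)CCc2ccoc2)C1(C)C | intermediate
22 | (1R,2R,4aS,6S,8aS)-2,5,5,8a-tetramethyl-1-[2-(2,3,7-trioxabicyclo[2.2.1]hept-5-en-5-yl)ethyl]decahydronaphthalene-1,6-diol (bridgehead epimers) | O[C@H]1CC[C@@]2(C)[C@@H](CC[C@@H](C)[C@]2(O)CCC2=CC3OOC2O3)C1(C)C | intermediate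
23 | 4-{2-[(1R,2R,4aS,6S,8aS)-1,6-dihydroxy-2,5,5,8a-tetramethyldecahydronaphthalen-1-yl]ethyl}-5-hydroxyfuran-2(5H)-one (hemiacetal epimers) | O[C@H]1CC[C@@]2(C)[C@@H](CC[C@@H](C)[C@]2(O)CCC2=CC(=O)OC2O)C1(C)C | intermediate
24 | 4-{2-[(1R,2R,4aS,6S,8aS)-1,6-dihydroxy-2,5,5,8a-tetramethyldecahydronaphthalen-1-yl]ethyl}furan-2(5H)-one | O[C@H]1CC[C@@]2(C)[C@@H](CC[C@@H](C)[C@]2(O)CCC2=CC(=O)OC2)C1(C)C | intermediate
25 | (2S,4aS,5R,6R,8aS)-5-hydroxy-1,1,4a,6-tetramethyl-5-[2-(5-oxo-2,5-dihydrofuran-3-yl)ethyl]decahydronaphthalen-2-yl acetate | CC(=O)O[C@H]1CC[C@@]2(C)[C@@H](CC[C@@H](C)[C@]2(O)CCC2=CC(=O)OC2)C1(C)C | target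

## Step count and risks

Total step count: 13. Longest linear sequence: 12 (steps 1–9 and 11–13; step 10 is the side branch).

Steps most likely to fail:

**Step 6.** The dearomatising cyclisation is new chemistry. It may give low enantioselectivity, or the phenoxide may oligomerise through intermolecular O-addition. The first thing to vary is the catalyst class (a bifunctional cinchona squaramide instead of the ammonium salt). Recrystallisation of 15 is the planned point for upgrading ee. The fallback changes the ring closure to an SN2 alkylation and anchors the absolute configuration at C3 by a reagent-controlled addition. It sets out from ester 8 and comes back at hydroxy ketone 15. DIBAL-H reduction at −78 °C gives the aldehyde 2-[3-(tert-butyldimethylsilyloxy)-2,4-dimethylphenyl]-2-methylpropanal F1. Catalytic asymmetric vinylation (divinylzinc, (−)-MIB, Si-face addition) gives the allylic alcohol (3S)-4-[3-(tert-butyldimethylsilyloxy)-2,4-dimethylphenyl]-4-methylpent-1-en-3-ol F2. Hydrozirconation–iodination (Cp2Zr(H)Cl, then I2) gives the primary iodide (3S)-4-[3-(tert-butyldimethylsilyloxy)-2,4-dimethylphenyl]-1-iodo-4-methylpentan-3-ol F3. TBAF (1.05 equiv, THF, 0.01 M) releases the phenoxide, which closes ring A by intramolecular ortho C-alkylation (6-exo-tet) to the dienone (6S,8aS)-6-hydroxy-2,5,5,8a-tetramethyl-6,7,8,8a-tetrahydronaphthalen-1(5H)-one F4. Only modest intrinsic selectivity is expected at C10 here, so the C10 epimer is removed by chromatography. Hydrogenation and methoxide equilibration as in step 7, without borohydride, then give 15.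

**Step 8.** The C9 ketone is flanked by a quaternary and a tertiary carbon and may resist the Wittig reagent or simply enolise.

**Step 11.** The furfuryl-type Grignard is ambident, and magnesium salts can isomerise the hindered spiro-epoxide to an aldehyde before C11 is attacked. The fallback uses a non-ambident sulfone carbanion without a Lewis acid. It sets out from 17 and 19 and comes back at 21. Chloride 19 and sodium benzenesulfinate (DMF, rt) give 3-[(phenylsulfonyl)methyl]furan F5. Its lithio derivative (n-BuLi, THF–HMPA, −78 °C to rt, 2.2 equiv) opens 17 at C11 to give the hydroxy sulfone (1R,2R,4aS,6S,8aS)-1-[2-(furan-3-yl)-2-(phenylsulfonyl)ethyl]-2,5,5,8a-tetramethyldecahydronaphthalene-1,6-diol F6 as a mixture at the sulfonyl carbon. Reductive desulfonylation (Na/Hg, Na2HPO4, MeOH) gives 21.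

## Further compounds

F1 | step 6 | 2-[3-(tert-butyldimethylsilyloxy)-2,4-dimethylphenyl]-2-methylpropanal | Cc1ccc(C(C)(C)C=O)c(C)c1O[Si](C)(C)C(C)(C)C
F2 | step 6 | (3S)-4-[3-(tert-butyldimethylsilyloxy)-2,4-dimethylphenyl]-4-methylpent-1-en-3-ol | C=C[C@H](O)C(C)(C)c1ccc(C)c(O[Si](C)(C)C(C)(C)C)c1C
F3 | step 6 | (3S)-4-[3-(tert-butyldimethylsilyloxy)-2,4-dimethylphenyl]-1-iodo-4-methylpentan-3-ol | ICC[C@H](O)C(C)(C)c1ccc(C)c(O[Si](C)(C)C(C)(C)C)c1C
F4 | step 6 | (6S,8aS)-6-hydroxy-2,5,5,8a-tetramethyl-6,7,8,8a-tetrahydronaphthalen-1(5H)-one | CC1=CC=C2C(C)(C)[C@@H](O)CC[C@]2(C)C1=O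
F5 | step 11 | 3-[(phenylsulfonyl)methyl]furan | O=S(=O)(Cc1ccoc1)c1ccccc1
F6 | step 11 | (1R,2R,4aS,6S,8aS)-1-[2-(furan-3-yl)-2-(phenylsulfonyl)ethyl]-2,5,5,8a-tetramethyldecahydronaphthalene-1,6-diol | O[C@H]1CC[C@@]2(C)[C@@H](CC[C@@H](C)[C@]2(O)CC(c2ccoc2)S(=O)(=O)c2ccccc2)C1(C)C
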